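The side chain is joined to the ring precursor at its methyl-bearing carbon C2′, which lies β to ring carbon C6 of the 1,2-dioxane. Before the peroxide ring exists, C6 can be a ketone carbonyl and C1′=C2′ an enone. A copper-catalysed asymmetric conjugate addition of 8-phenyloctylmagnesium bromide to an (E)-propenyl ketone that already carries C3–C5 and the C4 methyl stereocentre forms this C–C bond and sets C2′ in one operation. The ketone then becomes C6: methylenation, cobalt-catalysed hydroperoxysilylation, and closure of the hydroperoxide onto the C3 ketone of a β-keto ester give the dioxane hemiketal.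

Key step: step 2

Remark: ring numbering is O1, O2, C3 (hemiketal), C4, C5, C6, with side-chain carbons primed; C3 is an equilibrating hemiketal centre taken as thermodynamically controlled, and C6 is created by radical oxygenation without facial control, so the 6S epimer is obtained by separation at compound 12.

Step 1
Reactants: 1 methyl (2S)-3-bromo-2-methylpropanoate; 2 (2E)-but-2-enoyl chloride
Product: 4 methyl (2R,5E)-2-methyl-4-oxohept-5-enoate, via alkylzinc bromide 3 (not isolated)
Conditions: Zn dust (activated), LiCl, THF, 45 °C; then 2, Pd(PPh3)4 (5 mol %), THF, 0 °C → rt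
Reagents that add atoms: none
Why: Zinc insertion into the primary C–Br bond gives a configurationally stable β-zincio ester (the C2 stereocentre is not touched, its descriptor stays S), and Negishi-type palladium-catalysed acylation with the enoyl chloride should give the (E)-enone without conjugate addition.

Step 2
Reactants: 4 methyl (2R,5E)-2-methyl-4-oxohept-5-enoate; 5 (8-bromooctyl)benzene
Product: 7 methyl (2R,6R)-2,6-dimethyl-4-oxo-14-phenyltetradecanoate, via Grignard reagent 6 (not isolated)
Conditions: 5, Mg, Et2O, rt; added slowly to 4, CuBr·SMe2 (5 mol %), Josiphos (6 mol %), t-BuOMe, −75 °C; MeOH quench at −75 °C, aqueous work-up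
Reagents that add atoms: none
Why: Copper-catalysed asymmetric conjugate addition of a Grignard reagent to an acyclic enone: the alkyl group passes from magnesium to the chiral Cu(I)–diphosphine complex, which forms a π-complex with the enone, adds oxidatively at the β-carbon (C6 of 4) and reductively eliminates to form the C6–C7 bond of 7, leaving a magnesium enolate that is protonated on quench. No ring is closed. The new stereocentre C6 of 7 (C2′ of the target) is set by the ligand: the Josiphos antipode that directs the alkyl group to the Si face of C6 of 4 gives 6R (both antipodes are commercial), and the existing C2 centre, four bonds away, should have little influence. The step needs 1,4- over 1,2-addition and must spare the methyl ester; the ketone is the only Michael-activating group, its β-carbon carries only a methyl group, and copper catalysis with slow addition at −75 °C should leave both carbonyl groups untouched. The cold quench prevents Dieckmann-type closure of the magnesium enolate onto the ester.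

Step 3
Reactants: 7 methyl (2R,6R)-2,6-dimethyl-4-oxo-14-phenyltetradecanoate
Product: 8 methyl (2R,6R)-2,6-dimethyl-4-methylidene-14-phenyltetradecanoate
Conditions: Ph3PCH3Br (1.5 equiv), KOt-Bu (1.4 equiv), THF, 0 °C → rt
Reagents that add atoms: methyltriphenylphosphonium bromide, C[P+](c1ccccc1)(c1ccccc1)c1ccccc1.[Br-]
Why: Wittig methylenation of an unhindered dialkyl ketone; neither stereocentre is α to the ketone, and a slight deficit of base relative to the phosphonium salt avoids epimerisation α to the ester.

Step 4
Reactants: 8 methyl (2R,6R)-2,6-dimethyl-4-methylidene-14-phenyltetradecanoate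
Product: 9 tert-butyl (4R,8R)-4,8-dimethyl-6-methylidene-3-oxo-16-phenylhexadecanoate
Conditions: t-BuOAc, LDA (3 equiv each), THF, −78 °C; then 8, −78 → −30 °C; AcOH quench
Reagents that add atoms: tert-butyl acetate, CC(=O)OC(C)(C)C
Why: Crossed Claisen condensation: the lithium enolate of tert-butyl acetate adds to the methyl ester at low temperature and the β-keto ester formed is at once deprotonated at C2, which shields C4 from epimerisation.

Step 5
Reactants: 9 tert-butyl (4R,8R)-4,8-dimethyl-6-methylidene-3-oxo-16-phenylhexadecanoate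
Product: 10 tert-butyl (4R,6S,8R)-4,6,8-trimethyl-3-oxo-16-phenyl-6-[(triethylsilyl)peroxy]hexadecanoate
Conditions: Co(thd)2 (10 mol %), O2 (1 atm), Et3SiH, 1,2-dichloroethane, rt
Reagents that add atoms: dioxygen, O=O; triethylsilane, CC[SiH](CC)CC
Why: Mukaiyama–Isayama hydroperoxysilylation: cobalt hydride transfers a hydrogen atom to the terminal CH2, and the tertiary C6 radical is captured by O2 and silylated (Markovnikov), but this open-chain radical offers no useful facial bias, so 10 is expected together with its C6 epimer and the pair is carried on to the separation in step 6.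

Step 6
Reactants: 10 tert-butyl (4R,6S,8R)-4,6,8-trimethyl-3-oxo-16-phenyl-6-[(triethylsilyl)peroxy]hexadecanoate
Product: 12 tert-butyl 2-[(3S,4R,6S)-3-hydroxy-4,6-dimethyl-6-[(2R)-2-methyl-10-phenyldecyl]-1,2-dioxan-3-yl]acetate, via hydroperoxy ketone 11 (not isolated)
Conditions: 0.5 M aq HCl, THF, 0 °C → rt; chromatography (separation from the 6R epimer)
Reagents that add atoms: none
Why: Mild acid cleaves the Si–OO bond and the freed tertiary hydroperoxide adds to the C3 ketone (6-exo-trig hemiperketalisation); C3 should equilibrate to the anomerically favoured axial OH with the C4 methyl equatorial (3S), and the 6S and 6R hemiketals differ in which C6 group is axial, which should allow their separation.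

Step 7
Reactants: 12 tert-butyl 2-[(3S,4R,6S)-3-hydroxy-4,6-dimethyl-6-[(2R)-2-methyl-10-phenyldecyl]-1,2-dioxan-3-yl]acetate
Product: 13 2-[(3S,4R,6S)-3-hydroxy-4,6-dimethyl-6-[(2R)-2-methyl-10-phenyldecyl]-1,2-dioxan-3-yl]acetic acid
Conditions: TFA/CH2Cl2 (1:4), 0 °C; evaporation below 20 °C
Reagents that add atoms: none
Why: Acidolysis of the tert-butyl ester (E1 loss of isobutene) at 0 °C; the β-keto acid stays masked as the cyclic peroxy-hemiketal, which should suppress decarboxylation, and no stereocentre is involved.

Compound list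
1 | methyl (2S)-3-bromo-2-methylpropanoate | COC(=O)[C@H](C)CBr | starting material
2 | (2E)-but-2-enoyl chloride | C/C=C/C(=O)Cl | starting material
3 | [(2S)-3-methoxy-2-methyl-3-oxopropyl]zinc bromide | COC(=O)[C@H](C)C[Zn]Br | intermediate (not isolated)
4 | methyl (2R,5E)-2-methyl-4-oxohept-5-enoate | C/C=C/C(=O)C[C@@H](C)C(=O)OC | intermediate
5 | (8-bromooctyl)benzene | BrCCCCCCCCc1ccccc1 | starting material
6 | (8-phenyloctyl)magnesium bromide | Br[Mg]CCCCCCCCc1ccccc1 | intermediate (not isolated)
7 | methyl (2R,6R)-2,6-dimethyl-4-oxo-14-phenyltetradecanoate | C[C@H](CCCCCCCCc1ccccc1)CC(=O)C[C@@H](C)C(=O)OC | intermediate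
8 | methyl (2R,6R)-2,6-dimethyl-4-methylidene-14-phenyltetradecanoate | C[C@H](CCCCCCCCc1ccccc1)CC(=C)C[C@@H](C)C(=O)OC | intermediate
9 | tert-butyl (4R,8R)-4,8-dimethyl-6-methylidene-3-oxo-16-phenylhexadecanoate | C[C@H](CCCCCCCCc1ccccc1)CC(=C)C[C@@H](C)C(=O)CC(=O)OC(C)(C)C | intermediate
10 | tert-butyl (4R,6S,8R)-4,6,8-trimethyl-3-oxo-16-phenyl-6-[(triethylsilyl)peroxy]hexadecanoate | C[C@H](CCCCCCCCc1ccccc1)C[C@](C)(OO[Si](CC)(CC)CC)C[C@@H](C)C(=O)CC(=O)OC(C)(C)C | intermediate
11 | tert-butyl (4R,6S,8R)-6-hydroperoxy-4,6,8-trimethyl-3-oxo-16-phenylhexadecanoate | C[C@H](CCCCCCCCc1ccccc1)C[C@](C)(OO)C[C@@H](C)C(=O)CC(=O)OC(C)(C)C | intermediate (not isolated)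
12 | tert-butyl 2-[(3S,4R,6S)-3-hydroxy-4,6-dimethyl-6-[(2R)-2-methyl-10-phenyldecyl]-1,2-dioxan-3-yl]acetate | C[C@H](CCCCCCCCc1ccccc1)C[C@@]1(C)C[C@@H](C)[C@](O)(CC(=O)OC(C)(C)C)OO1 | intermediate
13 | 2-[(3S,4R,6S)-3-hydroxy-4,6-dimethyl-6-[(2R)-2-methyl-10-phenyldecyl]-1,2-dioxan-3-yl]acetic acid | C[C@H](CCCCCCCCc1ccccc1)C[C@@]1(C)C[C@@H](C)[C@](O)(CC(=O)O)OO1 | target

Total step count: 7. Longest linear sequence: 7 steps (1 → 4 → 7 → 8 → 9 → 10 → 12 → 13).

Steps most likely to fail

Step 5. The capture of the open-chain C6 radical by O2 has no facial discrimination, so the 6R epimer forms alongside 10 and material is lost at the separation; chelation of the β-keto ester to cobalt may also slow the catalyst. The fallback replaces radical oxygenation by an ionic, chair-controlled ring closure. Setting out from 9, aqueous H2O2 converts the C3 ketone reversibly into its perhydrate, and Hg(OAc)2 (cycloperoxymercuration, 6-exo, Markovnikov) should give tert-butyl 2-[(3S,4R,6S)-6-[(acetoxymercurio)methyl]-3-hydroxy-4-methyl-6-[(2R)-2-methyl-10-phenyldecyl]-1,2-dioxan-3-yl]acetate F1. A chair transition state with the C4 methyl equatorial and the long C6 chain pseudo-equatorial should place CH2Hg axial. Alkaline NaBH4 demercuration at 0 °C turns CH2Hg into the axial methyl group and comes back to the route at 12.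

Step 2. The small β-methyl group and the α′-branched ketone may give insufficient enantiofacial discrimination, and 1,2-addition or Dieckmann closure of the enolate may compete. The fallback takes the C2′ configuration from the chiral pool by a stereospecific ring opening. Setting out from Grignard reagent 6 (from 5), copper-catalysed SN2 opening of commercial (4R)-4-methyloxetan-2-one (C[C@@H]1CC(=O)O1) at C4 with inversion (CuBr·SMe2 cat., THF/Me2S, −30 °C) should give (3R)-3-methyl-11-phenylundecanoic acid F2. EtSH, DCC and DMAP give S-ethyl (3R)-3-methyl-11-phenylundecanethioate F3. Fukuyama coupling of F3 with the zinc reagent 3 [PdCl2(PPh3)2, toluene/THF, rt] comes back to the route at 7.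

Step 7. Trifluoroacetic acid may ionise the tertiary C6–O bond or open the hemiketal, after which the free β-keto acid would decarboxylate. The fallback uses a fluoride-labile ester so that no strong acid is needed. Setting out from 8, crossed Claisen condensation with the lithium enolate of 2-(trimethylsilyl)ethyl acetate should give 2-(trimethylsilyl)ethyl (4R,8R)-4,8-dimethyl-6-methylidene-3-oxo-16-phenylhexadecanoate F4. Mukaiyama–Isayama hydroperoxysilylation gives 2-(trimethylsilyl)ethyl (4R,6S,8R)-4,6,8-trimethyl-3-oxo-16-phenyl-6-[(triethylsilyl)peroxy]hexadecanoate F5. Dilute HCl in THF frees 2-(trimethylsilyl)ethyl (4R,6S,8R)-6-hydroperoxy-4,6,8-trimethyl-3-oxo-16-phenylhexadecanoate F6 (not isolated), which closes to 2-(trimethylsilyl)ethyl 2-[(3S,4R,6S)-3-hydroxy-4,6-dimethyl-6-[(2R)-2-methyl-10-phenyldecyl]-1,2-dioxan-3-yl]acetate F7; the C6 epimers are separated here. TBAF buffered with AcOH in THF at 0 °C, then acidification to pH 4, comes back to the route at 13.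

Further compounds
F1 | step 5 | tert-butyl 2-[(3S,4R,6S)-6-[(acetoxymercurio)methyl]-3-hydroxy-4-methyl-6-[(2R)-2-methyl-10-phenyldecyl]-1,2-dioxan-3-yl]acetate | C[C@H](CCCCCCCCc1ccccc1)C[C@@]1(C[Hg]OC(C)=O)C[C@@H](C)[C@](O)(CC(=O)OC(C)(C)C)OO1
F2 | step 2 | (3R)-3-methyl-11-phenylundecanoic acid | C[C@H](CCCCCCCCc1ccccc1)CC(=O)O
F3 | step 2 | S-ethyl (3R)-3-methyl-11-phenylundecanethioate | C[C@H](CCCCCCCCc1ccccc1)CC(=O)SCC
F4 | step 7 | 2-(trimethylsilyl)ethyl (4R,8R)-4,8-dimethyl-6-methylidene-3-oxo-16-phenylhexadecanoate | C[C@H](CCCCCCCCc1ccccc1)CC(=C)C[C@@H](C)C(=O)CC(=O)OCC[Si](C)(C)C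
F5 | step 7 | 2-(trimethylsilyl)ethyl (4R,6S,8R)-4,6,8-trimethyl-3-oxo-16-phenyl-6-[(triethylsilyl)peroxy]hexadecanoate | C[C@H](CCCCCCCCc1ccccc1)C[C@](C)(OO[Si](CC)(CC)CC)C[C@@H](C)C(=O)CC(=O)OCC[Si](C)(C)C
F6 | step 7 | 2-(trimethylsilyl)ethyl (4R,6S,8R)-6-hydroperoxy-4,6,8-trimethyl-3-oxo-16-phenylhexadecanoate | C[C@H](CCCCCCCCc1ccccc1)C[C@](C)(OO)C[C@@H](C)C(=O)CC(=O)OCC[Si](C)(C)C
F7 | step 7 | 2-(trimethylsilyl)ethyl 2-[(3S,4R,6S)-3-hydroxy-4,6-dimethyl-6-[(2R)-2-methyl-10-phenyldecyl]-1,2-dioxan-3-yl]acetate | C[C@H](CCCCCCCCc1ccccc1)C[C@@]1(C)C[C@@H](C)[C@](O)(CC(=O)OCC[Si](C)(C)C)OO1
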